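Retrosynthesis first removes the seven O-benzyl groups. It then cuts C4–H of ring C and the interflavan bond C4(ring C)–C8(ring D), made from an aryllithium, a flavanone and hydride. Next come C3–H of ring F (ketone reduction), ring F itself at C3–C4 and O1–C2, and the C2–ring B bond of the upper unit.
Enabling feature: C4 of ring F sits on C4a of ring D, directly beside C8a–O1, so O1–C8a–C4a–C4 is a masked salicylaldehyde. C2 (benzylic to ring E) and C3 are the β- and α-carbons of a cinnamaldehyde, so one aminocatalytic oxa-Michael/aldol cascade makes O1–C2 and then closes ring F at C3–C4.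
The formyl group that this cascade leaves on C3 is a helper. It is oxidised and removed by Curtius rearrangement, which puts the oxygen on C3 and turns C4 into the methylene group.
Forward order: ring F is built on ring D (carrying ring E), followed by the C3 ketone, the cis-alcohol and the C8 bromide. Separately, a chromone (rings A and C) receives ring B. The two halves are then joined at C8–C4, the cation is reduced, and the benzyl groups are removed.
Stereochemistry: C2 of ring F comes from the prolinol catalyst, and C3 of ring F from substrate-controlled hydride attack on the ketone. C2 of ring C comes from the chiral rhodium catalyst, and C4 of ring C from pseudoaxial hydride delivery governed by C2 of ring C.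
Key step: step 3

Assumption: the sense of induction in steps 3 and 10 is assigned from the accepted face-shielding models of the two catalysts. If either runs the other way, the antipodal catalyst or ligand would be used.

Step 1
Reactants: 1 2,4,6-trihydroxybenzaldehyde
Product: 2 2,4-bis(benzyloxy)-6-hydroxybenzaldehyde
Conditions: BnBr (2.1 equiv), K2CO3, DMF, 25 °C
Reagents that add atoms: benzyl bromide, BrCc1ccccc1
Why: Williamson etherification should alkylate the para-hydroxyl and one ortho-hydroxyl, while the remaining ortho-hydroxyl is held back by its hydrogen bond to the formyl group, so that exactly the future O1 stays free.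

Step 2
Reactants: 3 3,4-bis(benzyloxy)benzaldehyde
Product: 4 (E)-3-[3,4-bis(benzyloxy)phenyl]prop-2-enal
Conditions: Ph3P=CHCHO, toluene, 90 °C
Reagents that add atoms: (triphenylphosphoranylidene)acetaldehyde, O=CC=P(c1ccccc1)(c1ccccc1)c1ccccc1
Why: Wittig reaction with a stabilised ylide, which should give the E-enal by two-carbon homologation of the aromatic aldehyde.

Step 3
Reactants: 2 2,4-bis(benzyloxy)-6-hydroxybenzaldehyde; 4 (E)-3-[3,4-bis(benzyloxy)phenyl]prop-2-enal
Product: 7 (R)-5,7-bis(benzyloxy)-2-[3,4-bis(benzyloxy)phenyl]-2H-chromene-3-carbaldehyde, via oxa-Michael adduct 5 (not isolated), via aldol adduct 6 (not isolated)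
Conditions: (S)-α,α-diphenylprolinol trimethylsilyl ether (20 mol %), 2-nitrobenzoic acid (20 mol %), 4 Å MS, toluene, 25 °C, dark
Reagents that add atoms: none
Why: Enal 4 condenses with the secondary amine to an E-iminium ion, the phenol oxygen O1 of 2 adds to its β-carbon (future C2) from the face left open by the diphenyl(silyloxy)methyl group, and the enamine form of 5 then attacks the ortho-formyl carbon (future C4) through its α-carbon (future C3), which forges C3–C4 and closes ring F before loss of water from 6 and hydrolysis release 7 and the catalyst. This is the aminocatalytic domino oxa-Michael/aldol condensation of salicylaldehydes with enals (iminium–enamine activation). Ring F closes in a 6-(enolexo)-exo-trig mode, helped by ring D, which holds O1, C8a, C4a and the formyl carbon coplanar and close to the enamine. The only stereocentre that persists, C2, is set by the catalyst's shielding of one iminium face ((S)-catalyst gives R), whereas the C3 and C4 centres of 6 are erased by the dehydration, which also makes the reversible oxa-Michael step irreversible overall. O-attack rather than C-attack of ring D, and reaction at one oxygen only, are secured by the benzyl ethers on O5 and O7 and by the deactivating formyl group, and only the α-carbon of the enamine can reach the formyl carbon, so no other ring size competes.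

Step 4
Reactants: 7 (R)-5,7-bis(benzyloxy)-2-[3,4-bis(benzyloxy)phenyl]-2H-chromene-3-carbaldehyde
Product: 8 (R)-5,7-bis(benzyloxy)-2-[3,4-bis(benzyloxy)phenyl]-2H-chromene-3-carboxylic acid
Conditions: NaClO2, NaH2PO4, 2-methylbut-2-ene (large excess), t-BuOH/THF/H2O, 0 °C
Reagents that add atoms: sodium chlorite, [Na+].[O-]Cl=O
Why: Pinnick oxidation should convert the enal chemoselectively into the acid under buffered conditions, with the alkene scavenger keeping hypochlorous acid away from electron-rich ring D and the allylic C2 centre left untouched.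

Step 5
Reactants: 8 (R)-5,7-bis(benzyloxy)-2-[3,4-bis(benzyloxy)phenyl]-2H-chromene-3-carboxylic acid
Product: 11 (2R)-5,7-bis(benzyloxy)-2-[3,4-bis(benzyloxy)phenyl]chroman-3-one, via acyl azide 9 (not isolated), via vinyl isocyanate 10 (not isolated)
Conditions: (PhO)2P(O)N3, Et3N, toluene, 25 → 80 °C, dark; then 1 M aq. HCl, THF, 25 °C
Reagents that add atoms: water, O; diphenylphosphoryl azide, [N-]=[N+]=NP(=O)(Oc1ccccc1)Oc1ccccc1 (nitrogen in 9 and 10 only)
Why: Curtius rearrangement of the α,β-unsaturated acyl azide moves C3 from carbon to nitrogen, and mild acid hydrolysis of the vinyl isocyanate (carbamic acid, enamine, protonation at C4, imine hydrolysis) should unveil the C3 ketone and the C4 methylene, which is the established route from 2H-chromene-3-carboxylic acids to chroman-3-ones.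

Step 6
Reactants: 11 (2R)-5,7-bis(benzyloxy)-2-[3,4-bis(benzyloxy)phenyl]chroman-3-one
Product: 12 (2R,3R)-5,7-bis(benzyloxy)-2-[3,4-bis(benzyloxy)phenyl]chroman-3-ol (5,7,3',4'-tetra-O-benzyl-(−)-epicatechin)
Conditions: LiBH(s-Bu)3, LiBr, THF, −78 °C; then H2O
Reagents that add atoms: none
Why: In this substrate-controlled ketone reduction the bulky borohydride should attack C3 from the less hindered equatorial direction of the half-chair in which ring E is equatorial, placing the new hydroxyl axial and cis to ring E (2R,3R), as known for this type of flavan-3-one.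

Step 7
Reactants: 12 (2R,3R)-5,7-bis(benzyloxy)-2-[3,4-bis(benzyloxy)phenyl]chroman-3-ol
Product: 13 (2R,3R)-3,5,7-tris(benzyloxy)-2-[3,4-bis(benzyloxy)phenyl]chroman
Conditions: NaH, BnBr, DMF, 0 → 25 °C
Reagents that add atoms: benzyl bromide, BrCc1ccccc1
Why: Williamson etherification of the secondary alkoxide masks the only acidic proton before the lithiation, using a group that falls in the final hydrogenolysis.

Step 8
Reactants: 13 (2R,3R)-3,5,7-tris(benzyloxy)-2-[3,4-bis(benzyloxy)phenyl]chroman
Product: 14 (2R,3R)-3,5,7-tris(benzyloxy)-2-[3,4-bis(benzyloxy)phenyl]-8-bromochroman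
Conditions: NBS, CH2Cl2, −78 → 25 °C
Reagents that add atoms: N-bromosuccinimide, O=C1CCC(=O)N1Br
Why: Electrophilic aromatic bromination of 5,7-di-O-benzyl flavan-3-ols is known to go to C8, the ring D position ortho to O1 and para to the 5-benzyloxy group, rather than to C6 between two benzyloxy groups.

Step 9
Reactants: 15 7-hydroxy-4H-chromen-4-one
Product: 16 7-(benzyloxy)-4H-chromen-4-one
Conditions: BnBr, K2CO3, acetone, 56 °C
Reagents that add atoms: benzyl bromide, BrCc1ccccc1
Why: Williamson etherification of the acidic 7-hydroxyl under conditions that leave the pyranone ring intact.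

Step 10
Reactants: 16 7-(benzyloxy)-4H-chromen-4-one; 17 [4-(benzyloxy)phenyl]boronic acid
Product: 18 (S)-7-(benzyloxy)-2-[4-(benzyloxy)phenyl]chroman-4-one
Conditions: [Rh(OH)(cod)]2 (1.5 mol %), (S)-MeO-F12-BIPHEP (3.3 mol %), toluene/H2O, 25 °C
Reagents that add atoms: none
Why: In this rhodium-catalysed asymmetric 1,4-addition of an arylboronic acid to a chromone (Hayashi–Miyaura reaction) the aryl-rhodium species adds to C2 on the face left open by the (S)-bisphosphine to set (2S), and the near-neutral medium avoids ring opening of the flavanone.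

Step 11
Reactants: 14 (2R,3R)-3,5,7-tris(benzyloxy)-2-[3,4-bis(benzyloxy)phenyl]-8-bromochroman; 18 (S)-7-(benzyloxy)-2-[4-(benzyloxy)phenyl]chroman-4-one
Product: 20 (2S)-7-(benzyloxy)-2-[4-(benzyloxy)phenyl]-4-{(2R,3R)-3,5,7-tris(benzyloxy)-2-[3,4-bis(benzyloxy)phenyl]chroman-8-yl}chroman-4-ol (carbinol configuration not assigned), via aryllithium 19 (not isolated)
Conditions: t-BuLi (2 equiv), THF, −78 °C; then 18, −78 → 0 °C; then H2O
Reagents that add atoms: tert-butyllithium, [Li]C(C)(C)C (lithium in 19 only)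
Why: Bromine–lithium exchange followed by 1,2-addition of the C8 aryllithium to the C4 carbonyl forms the interflavan bond regiospecifically at C8, a union known for protected 8-bromoflavan-3-ols and flavan-4-ones, and the carbinol configuration is of no consequence because this centre is ionised in the next step.

Step 12
Reactants: 20 the tertiary 4-arylflavan-4-ol
Product: 21 hepta-O-benzyl ether of the target, (2R,3R)-3,5,7-tris(benzyloxy)-2-[3,4-bis(benzyloxy)phenyl]-8-{(2S,4S)-7-(benzyloxy)-2-[4-(benzyloxy)phenyl]chroman-4-yl}chroman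
Conditions: Bu3SnH, CF3CO2H, CH2Cl2, 0 °C
Reagents that add atoms: none
Why: In this ionic hydrogenation the acid ionises the tertiary bis-benzylic alcohol to the C4 cation stabilised by rings A and D, and the tin hydride should deliver hydride along the pseudoaxial trajectory on the face of axial H-2, so that ring D ends equatorial and cis to ring B (4S).

Step 13
Reactants: 21 hepta-O-benzyl ether of the target
Product: 22 (2R,3R)-2-(3,4-dihydroxyphenyl)-8-[(2S,4S)-7-hydroxy-2-(4-hydroxyphenyl)chroman-4-yl]chroman-3,5,7-triol (target)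
Conditions: H2 (1 atm), Pd(OH)2/C, THF/MeOH, 25 °C
Reagents that add atoms: none
Why: Catalytic hydrogenolysis should remove all seven benzyl ethers under neutral conditions that leave the cyclic benzylic C2–O1 bonds, the interflavan bond and the four stereocentres untouched.

Compound list
1 | 2,4,6-trihydroxybenzaldehyde | O=Cc1c(O)cc(O)cc1O | starting material
2 | 2,4-bis(benzyloxy)-6-hydroxybenzaldehyde | O=Cc1c(O)cc(OCc2ccccc2)cc1OCc1ccccc1 | intermediate
3 | 3,4-bis(benzyloxy)benzaldehyde | O=Cc1ccc(OCc2ccccc2)c(OCc2ccccc2)c1 | starting material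
4 | (E)-3-[3,4-bis(benzyloxy)phenyl]prop-2-enal | O=C/C=C/c1ccc(OCc2ccccc2)c(OCc2ccccc2)c1 | intermediate
5 | (S)-3-[3,4-bis(benzyloxy)phenyl]-3-[3,5-bis(benzyloxy)-2-formylphenoxy]propanal, drawn as the free aldehyde (present in the flask as its enamine with the catalyst) | O=CC[C@H](Oc1cc(OCc2ccccc2)cc(OCc2ccccc2)c1C=O)c1ccc(OCc2ccccc2)c(OCc2ccccc2)c1 | intermediate
6 | (2S)-5,7-bis(benzyloxy)-2-[3,4-bis(benzyloxy)phenyl]-4-hydroxychroman-3-carbaldehyde (same spatial arrangement at C2 as in 7; C3 and C4 unassigned) | O=CC1C(O)c2c(OCc3ccccc3)cc(OCc3ccccc3)cc2O[C@@H]1c1ccc(OCc2ccccc2)c(OCc2ccccc2)c1 | intermediate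
7 | (R)-5,7-bis(benzyloxy)-2-[3,4-bis(benzyloxy)phenyl]-2H-chromene-3-carbaldehyde | O=CC1=Cc2c(OCc3ccccc3)cc(OCc3ccccc3)cc2O[C@@H]1c1ccc(OCc2ccccc2)c(OCc2ccccc2)c1 | intermediate
8 | (R)-5,7-bis(benzyloxy)-2-[3,4-bis(benzyloxy)phenyl]-2H-chromene-3-carboxylic acid | OC(=O)C1=Cc2c(OCc3ccccc3)cc(OCc3ccccc3)cc2O[C@@H]1c1ccc(OCc2ccccc2)c(OCc2ccccc2)c1 | intermediate
9 | (R)-5,7-bis(benzyloxy)-2-[3,4-bis(benzyloxy)phenyl]-2H-chromene-3-carbonyl azide | [N-]=[N+]=NC(=O)C1=Cc2c(OCc3ccccc3)cc(OCc3ccccc3)cc2O[C@@H]1c1ccc(OCc2ccccc2)c(OCc2ccccc2)c1 | intermediate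
10 | (R)-5,7-bis(benzyloxy)-2-[3,4-bis(benzyloxy)phenyl]-3-isocyanato-2H-chromene | O=C=NC1=Cc2c(OCc3ccccc3)cc(OCc3ccccc3)cc2O[C@@H]1c1ccc(OCc2ccccc2)c(OCc2ccccc2)c1 | intermediate
11 | (2R)-5,7-bis(benzyloxy)-2-[3,4-bis(benzyloxy)phenyl]chroman-3-one | O=C1Cc2c(OCc3ccccc3)cc(OCc3ccccc3)cc2O[C@@H]1c1ccc(OCc2ccccc2)c(OCc2ccccc2)c1 | intermediate
12 | (2R,3R)-5,7-bis(benzyloxy)-2-[3,4-bis(benzyloxy)phenyl]chroman-3-ol | O[C@@H]1Cc2c(OCc3ccccc3)cc(OCc3ccccc3)cc2O[C@@H]1c1ccc(OCc2ccccc2)c(OCc2ccccc2)c1 | intermediate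
13 | (2R,3R)-3,5,7-tris(benzyloxy)-2-[3,4-bis(benzyloxy)phenyl]chroman | C(c1ccccc1)O[C@@H]1Cc2c(OCc3ccccc3)cc(OCc3ccccc3)cc2O[C@@H]1c1ccc(OCc2ccccc2)c(OCc2ccccc2)c1 | intermediate
14 | (2R,3R)-3,5,7-tris(benzyloxy)-2-[3,4-bis(benzyloxy)phenyl]-8-bromochroman | C(c1ccccc1)O[C@@H]1Cc2c(OCc3ccccc3)cc(OCc3ccccc3)c(Br)c2O[C@@H]1c1ccc(OCc2ccccc2)c(OCc2ccccc2)c1 | intermediate
15 | 7-hydroxy-4H-chromen-4-one | O=c1ccoc2cc(O)ccc12 | starting material
16 | 7-(benzyloxy)-4H-chromen-4-one | O=c1ccoc2cc(OCc3ccccc3)ccc12 | intermediate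
17 | [4-(benzyloxy)phenyl]boronic acid | OB(O)c1ccc(OCc2ccccc2)cc1 | starting material
18 | (S)-7-(benzyloxy)-2-[4-(benzyloxy)phenyl]chroman-4-one | O=C1C[C@@H](c2ccc(OCc3ccccc3)cc2)Oc2cc(OCc3ccccc3)ccc12 | intermediate
19 | {(2R,3R)-3,5,7-tris(benzyloxy)-2-[3,4-bis(benzyloxy)phenyl]chroman-8-yl}lithium | [Li]c1c(OCc2ccccc2)cc(OCc2ccccc2)c2c1O[C@H](c1ccc(OCc3ccccc3)c(OCc3ccccc3)c1)[C@H](OCc1ccccc1)C2 | intermediate
20 | (2S)-7-(benzyloxy)-2-[4-(benzyloxy)phenyl]-4-{(2R,3R)-3,5,7-tris(benzyloxy)-2-[3,4-bis(benzyloxy)phenyl]chroman-8-yl}chroman-4-ol (carbinol carbon unassigned) | OC1(C[C@@H](c2ccc(OCc3ccccc3)cc2)Oc2cc(OCc3ccccc3)ccc12)c1c(OCc2ccccc2)cc(OCc2ccccc2)c2c1O[C@H](c1ccc(OCc3ccccc3)c(OCc3ccccc3)c1)[C@H](OCc1ccccc1)C2 | intermediate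
21 | hepta-O-benzyl ether of the target, (2S,4S) in the upper unit and (2R,3R) in the lower unit | C(c1ccccc1)Oc1ccc([C@@H]2C[C@H](c3c(OCc5ccccc5)cc(OCc5ccccc5)c4c3O[C@H](c3ccc(OCc5ccccc5)c(OCc5ccccc5)c3)[C@H](OCc3ccccc3)C4)c3ccc(OCc4ccccc4)cc3O2)cc1 | intermediate
22 | (2R,3R)-2-(3,4-dihydroxyphenyl)-8-[(2S,4S)-7-hydroxy-2-(4-hydroxyphenyl)chroman-4-yl]chroman-3,5,7-triol | Oc1ccc([C@@H]2C[C@H](c3c(O)cc(O)c4c3O[C@H](c3ccc(O)c(O)c3)[C@H](O)C4)c3ccc(O)cc3O2)cc1 | target

Total step count: 13. Longest linear sequence: 10 (steps 1, 3, 4, 5, 6, 7, 8, 11, 12, 13).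

Steps most likely to fail

Step 3.
- **Risk:** the aldol closure onto the electron-rich, doubly ortho-substituted formyl group may be slow. The reversible oxa-Michael addition could then stall, or the enantioselectivity could erode.
- **Fallback:** it sets out from 2 and 3 and returns at 11. Henry condensation of 3 with nitromethane (NH4OAc, AcOH, 100 °C) gives (E)-1,2-bis(benzyloxy)-4-(2-nitroethenyl)benzene F1. With a bifunctional tertiary amine–thiourea catalyst in toluene, 2 and F1 undergo the oxa-Michael/Henry/dehydration domino. Here the more nucleophilic nitronate closes the same C3–C4 bond, giving (R)-5,7-bis(benzyloxy)-2-[3,4-bis(benzyloxy)phenyl]-3-nitro-2H-chromene F2.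
- **Return to the route:** reduction of the nitroalkene with CrCl2 in THF/aq. HCl (oxime, imine, hydrolysis) leads to ketone 11 and makes steps 4 and 5 unnecessary. Any minor antipode at C2 becomes a separable diastereomer after step 11.

Step 5.
- **Risk:** configuration at C2 may be lost, either by thermal electrocyclic opening of the 2H-chromene at 80 °C or by imine–enamine tautomerism during the hydrolysis.
- **Fallback:** it sets out from 7 and returns at 11. Baeyer–Villiger oxidation of enal 7 with vinyl migration (30 % H2O2, catalytic bis(2-nitrophenyl) diselenide, CH2Cl2, 0 → 25 °C) gives (R)-5,7-bis(benzyloxy)-2-[3,4-bis(benzyloxy)phenyl]-2H-chromen-3-yl formate F3. Methanolysis of F3 (KHCO3, MeOH, 0 °C) releases 11 without heating and without nitrogen intermediates. Steps 4 and 5 are replaced.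

Step 11.
- **Risk:** the hindered aryllithium may deprotonate the flavanone at C3. β-Elimination of the ring A phenoxide (opening of ring C) would then compete with 1,2-addition.

Further compounds
F1 | step 3 | (E)-1,2-bis(benzyloxy)-4-(2-nitroethenyl)benzene | O=[N+]([O-])/C=C/c1ccc(OCc2ccccc2)c(OCc2ccccc2)c1
F2 | step 3 | (R)-5,7-bis(benzyloxy)-2-[3,4-bis(benzyloxy)phenyl]-3-nitro-2H-chromene | O=[N+]([O-])C1=Cc2c(OCc3ccccc3)cc(OCc3ccccc3)cc2O[C@@H]1c1ccc(OCc2ccccc2)c(OCc2ccccc2)c1
F3 | step 5 | (R)-5,7-bis(benzyloxy)-2-[3,4-bis(benzyloxy)phenyl]-2H-chromen-3-yl formate | O=COC1=Cc2c(OCc3ccccc3)cc(OCc3ccccc3)cc2O[C@@H]1c1ccc(OCc2ccccc2)c(OCc2ccccc2)c1
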